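**Retrosynthetic overview**
1. Numbering: cyclohexene C1 (quaternary; CH3 and styryl), C2 (CH–aryl), C3=C4(CH3), C5H2, C6H2; Cα is the styryl carbon on C1. Last disconnection: Cα=Cβ, by Horner–Wadsworth–Emmons olefination of a C1 aldehyde with a coumarin-8-ylmethyl phosphonate.
2. Key disconnection: ring bonds C4–C5 and C1–C2, made in one flask as a formal [3+3] union of enone 4 (C2, C3, C4, aryl, methyl) with the 3-(methoxycarbonyl)butyl group of zinc reagent 9 (C5, C6, C1, its methyl, Cα as ester). The sequence is asymmetric 1,2-alkylation, lactonisation, then boat Ireland–Claisen rearrangement.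
3. Enabling feature: with Cα as a carboxyl, Cα–C1–C2–C3=C4 is a γ,δ-unsaturated carbonyl (Claisen retron), and C4 is tied back to C1 through C5–C6. The allyl vinyl ether is therefore a six-membered lactone (temporary O–C4 bond) that forces a boat transition state; its carbinol stereocentre relays chirality to C1 and C2 and disappears when C4 becomes sp2.
4. Ring order: both coumarin bicycles are bought intact; the temporary oxan-2-one forms and is consumed inside the key step; the cyclohexene is the only ring built.

Key step: step 5

Assumption: compound 1 (8-formylumbelliferone) is taken as a catalogue compound; if unavailable it is one Duff formylation from umbelliferone, which changes nothing downstream.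

Step 1
Reactants: 1 7-hydroxy-2-oxo-2H-chromene-8-carbaldehyde
Product: 2 7-methoxy-2-oxo-2H-chromene-8-carbaldehyde
Conditions: MeI, K2CO3, DMF, rt
Reagents that add atoms: iodomethane CI
Why: Williamson O-methylation of the phenol under mild carbonate base, which leaves the aldehyde and the lactone untouched.

Step 2
Reactants: 2 7-methoxy-2-oxo-2H-chromene-8-carbaldehyde; 3 1-(triphenyl-λ5-phosphanylidene)propan-2-one
Product: 4 7-methoxy-8-[(1E)-3-oxobut-1-en-1-yl]-2H-chromen-2-one
Conditions: toluene, 100 °C
Reagents that add atoms: none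
Why: Wittig olefination with a stabilised acyl ylide is base-free and should give the (E)-enone by thermodynamic control of the oxaphosphetane.

Step 3
Reactants: 5 3-methyloxolan-2-one (α-methyl-γ-butyrolactone, racemic)
Product: 7 methyl 4-iodo-2-methylbutanoate (racemic), via silyl iodoester 6 (not isolated)
Conditions: Me3SiI, CH2Cl2, rt; then MeOH, rt
Reagents that add atoms: iodotrimethylsilane C[Si](C)(C)I; methanol CO
Why: Silyl iodide ring-opening of the lactone (iodide SN2 at the O–CH2 carbon of the silylated lactone) followed by methanolysis and HI-catalysed Fischer esterification should give the ω-iodo ester, whose racemic α-centre is erased later.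

Step 4
Reactants: 7 methyl 4-iodo-2-methylbutanoate
Product: 9 (4-methoxy-3-methyl-4-oxobutyl)[(trimethylsilyl)methyl]zinc (used as a toluene–hexane solution), via alkylzinc iodide 8 (not isolated)
Conditions: Zn dust (activated with BrCH2CH2Br and Me3SiCl), THF, 40 °C; then Me3SiCH2Li (pentane), −78 °C to 0 °C; solvent exchanged to toluene–hexane, LiI filtered off
Reagents that add atoms: zinc [Zn]; (trimethylsilyl)methyllithium [Li]C[Si](C)(C)C
Why: Direct insertion of activated zinc into the primary C–I bond tolerates the ester, and transmetalation of the alkylzinc iodide with the silylmethyllithium at −78 °C should outrun attack on the ester, giving a mixed diorganozinc whose trimethylsilylmethyl group is a non-transferable dummy ligand.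

Step 5
Reactants: 4 7-methoxy-8-[(1E)-3-oxobut-1-en-1-yl]-2H-chromen-2-one; 9 (4-methoxy-3-methyl-4-oxobutyl)[(trimethylsilyl)methyl]zinc
Product: 14 (1S,2S)-2-(7-methoxy-2-oxo-2H-chromen-8-yl)-1,4-dimethylcyclohex-3-ene-1-carboxylic acid, via zinc alkoxide 10 (not isolated), via lactone 11 (not isolated), via silyl ketene acetal 12 (not isolated), via silyl ester 13 (not isolated)
Conditions: Ti(OiPr)4 (1.2 equiv), chiral trans-cyclohexane-1,2-diamine bis(hydroxycamphorsulfonamide) ligand (10 mol %, enantiomer chosen for Re-face alkyl transfer), toluene–hexane, rt; 60 °C; then THF, Me3SiCl, KN(SiMe3)2 (excess), −78 °C; 100 °C (sealed vessel); dilute aqueous HCl, 0 °C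
Reagents that add atoms: none
Why: The titanium complex of the chiral bis(sulfonamide) diol transfers the 3-(methoxycarbonyl)butyl group of 9 to the Re face of the ketone of 4 (1,2-addition, new bond C4–C5) while the trimethylsilylmethyl group stays on zinc; the tertiary (R)-alkoxide 10 closes to the temporary oxan-2-one 11, KN(SiMe3)2/Me3SiCl gives the endocyclic silyl ketene acetal 12, and heating triggers the Ireland–Claisen [3,3] shift (new bond C1–C2, lactone C–O bond broken) to silyl ester 13, hydrolysed to 14. The closest known reaction types are the titanium-promoted enantioselective addition of functionalised dialkylzincs to enone ketones, the same titanium-promoted alkyl transfer from mixed alkyl(trimethylsilylmethyl)zincs to aldehydes, and the Ireland–Claisen rearrangement of 6-alkenyl δ-lactone silyl ketene acetals to cyclohex-3-ene carboxylic acids. Ring closures: the oxan-2-one by 6-exo-trig acyl substitution of the alkoxide on the ester, and the cyclohexene by sigmatropic ring transposition in which the two alkene carbons take the place of the O–C(=O) unit of the lactone ring. Stereocentres: C1 and C2 are both set in the [3,3] step by suprafacial transfer from the carbinol centre, which is set by the chiral titanium complex and destroyed as it becomes C4; the lactone ring allows only the boat transition state, and boat plus (E)-alkene places the aryl group cis to the carboxyl carbon, as the target requires. The step needs 1,2- over 1,4-addition and ketone over aryl lactone (secured by the titanium–zinc pair), transfer of the ester-bearing alkyl group and not the silylmethyl group (secured by the α-silyl dummy ligand), one enantioface (ligand) and one ketene acetal geometry (fixed by the ring), while both α-methyl epimers of 11 converge on the same enolate and the slight excess of 9, the only other enolisable ester, is covered by the excess of base and silyl chloride.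

Step 6
Reactants: 14 (1S,2S)-2-(7-methoxy-2-oxo-2H-chromen-8-yl)-1,4-dimethylcyclohex-3-ene-1-carboxylic acid
Product: 16 (1S,2S)-2-(7-methoxy-2-oxo-2H-chromen-8-yl)-1,4-dimethylcyclohex-3-ene-1-carbaldehyde, via acid chloride 15 (not isolated)
Conditions: (COCl)2, cat. DMF, CH2Cl2, 0 °C to rt; evaporate; LiAlH(OtBu)3, THF, −78 °C
Reagents that add atoms: none
Why: Acid chloride formation (Vilsmeier-type activation) followed by Brown reduction with the hindered alkoxyaluminium hydride at −78 °C should stop at the aldehyde and spare both aryl lactones, and C1 has no α-hydrogen, so neither stereocentre can epimerise.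

Step 7
Reactants: 2 7-methoxy-2-oxo-2H-chromene-8-carbaldehyde
Product: 17 8-(hydroxymethyl)-7-methoxy-2H-chromen-2-one
Conditions: NaBH4 (0.3 equiv), THF–MeOH, 0 °C
Reagents that add atoms: none
Why: Borohydride 1,2-reduction of the aryl aldehyde is much faster at 0 °C than reduction of the coumarin lactone or its ring alkene.

Step 8
Reactants: 17 8-(hydroxymethyl)-7-methoxy-2H-chromen-2-one
Product: 18 8-(bromomethyl)-7-methoxy-2H-chromen-2-one
Conditions: PBr3, CH2Cl2, 0 °C to rt
Reagents that add atoms: phosphorus tribromide BrP(Br)Br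
Why: Bromination of the benzylic alcohol through its phosphite ester (SN2 by bromide).

Step 9
Reactants: 18 8-(bromomethyl)-7-methoxy-2H-chromen-2-one
Product: 19 diethyl [(7-methoxy-2-oxo-2H-chromen-8-yl)methyl]phosphonate
Conditions: P(OEt)3 (neat), 130 °C
Reagents that add atoms: triethyl phosphite CCOP(OCC)OCC
Why: Michaelis–Arbuzov reaction of the benzylic bromide, driven by loss of bromoethane.

Step 10
Reactants: 16 (1S,2S)-2-(7-methoxy-2-oxo-2H-chromen-8-yl)-1,4-dimethylcyclohex-3-ene-1-carbaldehyde; 19 diethyl [(7-methoxy-2-oxo-2H-chromen-8-yl)methyl]phosphonate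
Product: 20 7-methoxy-8-{(E)-2-[(1R,2R)-2-(7-methoxy-2-oxo-2H-chromen-8-yl)-1,4-dimethylcyclohex-3-en-1-yl]ethenyl}-2H-chromen-2-one (CNP0156435.1)
Conditions: NaN(SiMe3)2, THF, −78 °C to rt
Reagents that add atoms: none
Why: Horner–Wadsworth–Emmons olefination with the aryl-stabilised phosphonate anion should give the (E)-styryl alkene through reversible addition and syn elimination; no stereocentre is formed and the quaternary α-carbon cannot epimerise.

**Compound list**
1 | 7-hydroxy-2-oxo-2H-chromene-8-carbaldehyde | O=Cc1c(O)ccc2ccc(=O)oc12 | starting material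
2 | 7-methoxy-2-oxo-2H-chromene-8-carbaldehyde | COc1ccc2ccc(=O)oc2c1C=O | intermediate
3 | 1-(triphenyl-λ5-phosphanylidene)propan-2-one | CC(=O)C=P(c1ccccc1)(c1ccccc1)c1ccccc1 | starting material
4 | 7-methoxy-8-[(1E)-3-oxobut-1-en-1-yl]-2H-chromen-2-one | COc1ccc2ccc(=O)oc2c1/C=C/C(C)=O | intermediate
5 | 3-methyloxolan-2-one (racemic) | CC1CCOC1=O | starting material
6 | trimethylsilyl 4-iodo-2-methylbutanoate (racemic) | CC(CCI)C(=O)O[Si](C)(C)C | intermediate
7 | methyl 4-iodo-2-methylbutanoate (racemic) | COC(=O)C(C)CCI | intermediate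
8 | iodo(4-methoxy-3-methyl-4-oxobutyl)zinc | COC(=O)C(C)CC[Zn]I | intermediate
9 | (4-methoxy-3-methyl-4-oxobutyl)[(trimethylsilyl)methyl]zinc | COC(=O)C(C)CC[Zn]C[Si](C)(C)C | intermediate
10 | (trimethylsilylmethyl)zinc alkoxide of methyl (5R,6E)-5-hydroxy-7-(7-methoxy-2-oxo-2H-chromen-8-yl)-2,5-dimethylhept-6-enoate (C2 epimers) | COC(=O)C(C)CC[C@](C)(/C=C/c1c(OC)ccc2ccc(=O)oc12)O[Zn]C[Si](C)(C)C | intermediate
11 | (6R)-6-[(E)-2-(7-methoxy-2-oxo-2H-chromen-8-yl)ethenyl]-3,6-dimethyloxan-2-one (C3 epimers) | CC1CC[C@](C)(/C=C/c2c(OC)ccc3ccc(=O)oc23)OC1=O | intermediate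
12 | 8-{(E)-2-[(2R)-2,5-dimethyl-6-(trimethylsilyloxy)-3,4-dihydro-2H-pyran-2-yl]ethenyl}-7-methoxy-2H-chromen-2-one | C[C@]1(/C=C/c2c(OC)ccc3ccc(=O)oc23)CCC(C)=C(O[Si](C)(C)C)O1 | intermediate
13 | trimethylsilyl (1S,2S)-2-(7-methoxy-2-oxo-2H-chromen-8-yl)-1,4-dimethylcyclohex-3-ene-1-carboxylate | C[Si](C)(C)OC(=O)[C@@]1(C)CCC(C)=C[C@H]1c1c(OC)ccc2ccc(=O)oc12 | intermediate
14 | (1S,2S)-2-(7-methoxy-2-oxo-2H-chromen-8-yl)-1,4-dimethylcyclohex-3-ene-1-carboxylic acid (aryl cis to carboxyl) | OC(=O)[C@@]1(C)CCC(C)=C[C@H]1c1c(OC)ccc2ccc(=O)oc12 | intermediate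
15 | (1S,2S)-2-(7-methoxy-2-oxo-2H-chromen-8-yl)-1,4-dimethylcyclohex-3-ene-1-carbonyl chloride | ClC(=O)[C@@]1(C)CCC(C)=C[C@H]1c1c(OC)ccc2ccc(=O)oc12 | intermediate
16 | (1S,2S)-2-(7-methoxy-2-oxo-2H-chromen-8-yl)-1,4-dimethylcyclohex-3-ene-1-carbaldehyde | O=C[C@@]1(C)CCC(C)=C[C@H]1c1c(OC)ccc2ccc(=O)oc12 | intermediate
17 | 8-(hydroxymethyl)-7-methoxy-2H-chromen-2-one | COc1ccc2ccc(=O)oc2c1CO | intermediate
18 | 8-(bromomethyl)-7-methoxy-2H-chromen-2-one | COc1ccc2ccc(=O)oc2c1CBr | intermediate
19 | diethyl [(7-methoxy-2-oxo-2H-chromen-8-yl)methyl]phosphonate | CCOP(=O)(OCC)Cc1c(OC)ccc2ccc(=O)oc12 | intermediate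
20 | 7-methoxy-8-{(E)-2-[(1R,2R)-2-(7-methoxy-2-oxo-2H-chromen-8-yl)-1,4-dimethylcyclohex-3-en-1-yl]ethenyl}-2H-chromen-2-one | COc1ccc2ccc(=O)oc2c1/C=C/[C@@]1(C)CCC(C)=C[C@H]1c1c(OC)ccc2ccc(=O)oc12 | target

**Step count and risks**
Total step count: 10. Longest linear sequence: 5 steps (for example 1 → 2 → 4 → 14 → 16 → 20).

Steps most likely to fail:

Step 5. The risks are erosion of facial selectivity in the alkyl transfer (the mixed zinc reagent transfers its alkyl group more slowly than a symmetric dialkylzinc, so unselective background addition may compete), ring-opening of the lactone by titanium isopropoxide or interference of titanium and zinc alkoxides with enolisation and silylation, and ionisation of the tertiary allylic C–O bond before the rearrangement. The fallback sets out from 4 and 9 and returns at 14. The alkyl transfer is run with Ti(OiPr)4 and the racemic ligand, the mixture is worked up, and the racemic lactone 6-[(E)-2-(7-methoxy-2-oxo-2H-chromen-8-yl)ethenyl]-3,6-dimethyloxan-2-one F1 is isolated. Preparative chromatography on a chiral stationary phase with supercritical CO2 separates the (6R) series (both C3 epimers), which is compound 11. Isolated 11 is then enolised and rearranged on its own (KN(SiMe3)2, Me3SiCl, THF, −78 °C; toluene, 100 °C; dilute acid) to reach 14. Absolute configuration then comes from a resolution and not from the catalyst, and no titanium or zinc is present during enolisation.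

Step 10. The risks are slow addition of the phosphonate anion to the neopentyl-type aldehyde, competing conjugate addition of the anion to the coumarin rings, and loss of E selectivity. The fallback sets out from 16 and returns at 20. Wittig methylenation of 16 (Ph3P=CH2, THF, 0 °C) would give 8-[(1R,6R)-6-ethenyl-3,6-dimethylcyclohex-2-en-1-yl]-7-methoxy-2H-chromen-2-one F2. Separately, umbelliferone is iodinated (I2, KI, aqueous NH3) to 7-hydroxy-8-iodo-2H-chromen-2-one F3 and O-methylated (MeI, K2CO3) to 8-iodo-7-methoxy-2H-chromen-2-one F4. Heck coupling of F2 with F4 (Pd(OAc)2, P(o-tol)3, Et3N, DMF, 90 °C) should give 20 directly. Because C1 is quaternary, β-hydride elimination can only give the (E)-styryl alkene.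

Step 6. The risks are attack of hydride on the two aryl lactones, over-reduction of the aldehyde, and acid-promoted lactonisation of the carboxyl group onto the C3=C4 alkene during chloride formation. The fallback sets out from 14 and returns at 16. Carbodiimide coupling with ethanethiol (EDC hydrochloride, DMAP, CH2Cl2) would give S-ethyl (1S,2S)-2-(7-methoxy-2-oxo-2H-chromen-8-yl)-1,4-dimethylcyclohex-3-ene-1-carbothioate F5. Fukuyama reduction (Et3SiH, Pd/C, acetone, rt) should then give 16 under neutral, hydride-free conditions.

**Further compounds**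
F1 | step 5 | 6-[(E)-2-(7-methoxy-2-oxo-2H-chromen-8-yl)ethenyl]-3,6-dimethyloxan-2-one (racemic, C3 epimers) | CC1CCC(C)(/C=C/c2c(OC)ccc3ccc(=O)oc23)OC1=O
F2 | step 10 | 8-[(1R,6R)-6-ethenyl-3,6-dimethylcyclohex-2-en-1-yl]-7-methoxy-2H-chromen-2-one | C=C[C@@]1(C)CCC(C)=C[C@H]1c1c(OC)ccc2ccc(=O)oc12
F3 | step 10 | 7-hydroxy-8-iodo-2H-chromen-2-one | Oc1ccc2ccc(=O)oc2c1I
F4 | step 10 | 8-iodo-7-methoxy-2H-chromen-2-one | COc1ccc2ccc(=O)oc2c1I
F5 | step 6 | S-ethyl (1S,2S)-2-(7-methoxy-2-oxo-2H-chromen-8-yl)-1,4-dimethylcyclohex-3-ene-1-carbothioate | CCSC(=O)[C@@]1(C)CCC(C)=C[C@H]1c1c(OC)ccc2ccc(=O)oc12
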